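The pyranone ring (ring C) is opened across the ring A edge: the ortho pair O1–C8a / C4–C4a is read as an aryne retron, and the O1–C2–C3–C4 chain as an (S)-β-silyloxy ester whose C2 centre comes from asymmetric transfer hydrogenation. In the key step fluoride unmasks a cesium alkoxide and 3,5-dimethoxy-6-prenylbenzyne together; O-addition at C8a and acyl capture by the C4a carbanion forge both ring C bonds in one operation. The step exploits the C5 methoxy group beside C4a, which polarises the C4a≡C8a aryne. The precursors are ortho-silylaryl triflate 13 and silyl ether 5. Ring A derives from symmetric 3,5-dimethoxyphenol; the C4 carbonyl later tells its two methyl ethers apart.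

Key step: step 8

Assumption: the stereodescriptor in the SMILES is read as (2S). Flavanone numbering is used throughout (O1, C2, C3, C4, C4a, C5–C8, C8a; ring A = benzo ring, ring B = 2-aryl ring, ring C = pyranone).

Step 1
Reactants: 1 1-(3-hydroxy-4-methoxyphenyl)ethanone
Product: 2 1-[4-methoxy-3-(methoxymethoxy)phenyl]ethanone
Conditions: MOMCl, i-Pr2NEt, CH2Cl2, 0 °C to rt
Reagents that add atoms: chloromethyl methyl ether COCCl
Why: O-Alkylation of the phenol with the α-chloro ether (Williamson-type etherification) masks the only acidic O–H as an acetal that withstands NaH, transfer hydrogenation and fluoride.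

Step 2
Reactants: 2 1-[4-methoxy-3-(methoxymethoxy)phenyl]ethanone
Product: 3 methyl 3-[4-methoxy-3-(methoxymethoxy)phenyl]-3-oxopropanoate
Conditions: NaH (2.5 equiv), (MeO)2CO, THF, reflux; AcOH quench
Reagents that add atoms: dimethyl carbonate COC(=O)OC
Why: Crossed Claisen condensation of the methyl ketone enolate with the non-enolisable carbonate, driven by formation of the stabilised sodium enolate of the β-keto ester.

Step 3
Reactants: 3 methyl 3-[4-methoxy-3-(methoxymethoxy)phenyl]-3-oxopropanoate
Product: 4 methyl (3S)-3-hydroxy-3-[4-methoxy-3-(methoxymethoxy)phenyl]propanoate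
Conditions: RuCl[(S,S)-TsDPEN](p-cymene) (1 mol%), HCO2H/Et3N (5:2), EtOAc, 40 °C
Reagents that add atoms: none
Why: Noyori–Ikariya asymmetric transfer hydrogenation, in which hydride and proton are delivered through the six-membered Ru–H/N–H transition state with the aryl group held under the cymene ligand by a CH/π contact, so that the (S,S)-ligand sets the (S)-carbinol centre (the later C2) under catalyst control while the ester is not reduced.

Step 4
Reactants: 4 methyl (3S)-3-hydroxy-3-[4-methoxy-3-(methoxymethoxy)phenyl]propanoate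
Product: 5 methyl (3S)-3-[4-methoxy-3-(methoxymethoxy)phenyl]-3-[(trimethylsilyl)oxy]propanoate
Conditions: TMSCl, imidazole, CH2Cl2, 0 °C
Reagents that add atoms: chlorotrimethylsilane C[Si](C)(C)Cl
Why: Routine silylation of a secondary alcohol that removes the only O–H, so that fluoride can later release an alkoxide with no proton source present; the stereocentre is not involved.

Step 5
Reactants: 6 3,5-dimethoxyphenol
Product: 7 3,5-dimethoxyphenyl N-isopropylcarbamate
Conditions: i-PrNCO, Et3N (cat.), CH2Cl2, rt
Reagents that add atoms: isopropyl isocyanate CC(C)N=C=O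
Why: Amine-catalysed addition of the phenol to the isocyanate gives the N-isopropyl carbamate, a strong ortho-directing group that can later be removed by fragmentation without attack at the hindered aryl oxygen.

Step 6
Reactants: 7 3,5-dimethoxyphenyl N-isopropylcarbamate
Product: 11 3,5-dimethoxy-2-(3-methylbut-2-en-1-yl)-6-(trimethylsilyl)phenyl N-isopropylcarbamate, via N-silyl carbamate 8 (not isolated), via N-silyl C-silyl carbamate 9 (not isolated), via N-silyl prenyl carbamate 10 (not isolated)
Conditions: TBSOTf, TMEDA, Et2O, 0 °C to rt; n-BuLi (2 equiv), TMEDA, −78 °C; TMSCl (1.1 equiv), −78 to 0 °C; n-BuLi (1.3 equiv), −78 °C; CuBr·SMe2, −78 to −40 °C; prenyl bromide, to 0 °C; aq. NH4Cl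
Reagents that add atoms: chlorotrimethylsilane C[Si](C)(C)Cl; 1-bromo-3-methylbut-2-ene CC(C)=CCBr (the TBS group of TBSOTf, CC(C)(C)[Si](C)(C)OS(=O)(=O)C(F)(F)F, stays only in 8, 9 and 10)
Why: Two consecutive directed ortho-metalations in one flask on a carbamate that is N-silylated once: the first lithiation, directed jointly by the carbamate and the neighbouring methoxy group to C2 (C6 is equivalent by symmetry, C4 between two methoxy groups is less activated), is trapped by TMSCl to give 9, the second takes the only position still flanked by the carbamate and, after transmetalation to copper, the aryl group displaces bromide from prenyl bromide at its primary carbon (allylic substitution), and the N–Si bond is hydrolysed on work-up; silicon is brought in before the prenyl group so that no alkyllithium meets a benzylic allylic CH2.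

Step 7
Reactants: 11 3,5-dimethoxy-2-(3-methylbut-2-en-1-yl)-6-(trimethylsilyl)phenyl N-isopropylcarbamate
Product: 13 3,5-dimethoxy-2-(3-methylbut-2-en-1-yl)-6-(trimethylsilyl)phenyl trifluoromethanesulfonate, via silyl phenol 12 (not isolated)
Conditions: DBU, Et2NH, MeCN, 40 °C; then PhNTf2, rt
Reagents that add atoms: N-phenylbis(trifluoromethanesulfonimide) O=S(=O)(N(c1ccccc1)S(=O)(=O)C(F)(F)F)C(F)(F)F
Why: DBU deprotonates the carbamate N–H and the anion fragments (E1cB) to the phenoxide and isopropyl isocyanate, which Et2NH traps as the urea, and the phenoxide is sulfonylated in the same flask by PhNTf2 to give the ortho-silylaryl triflate.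

Step 8
Reactants: 5 methyl (3S)-3-[4-methoxy-3-(methoxymethoxy)phenyl]-3-[(trimethylsilyl)oxy]propanoate; 13 3,5-dimethoxy-2-(3-methylbut-2-en-1-yl)-6-(trimethylsilyl)phenyl trifluoromethanesulfonate
Product: 16 (2S)-5,7-dimethoxy-2-[4-methoxy-3-(methoxymethoxy)phenyl]-8-(3-methylbut-2-en-1-yl)-2,3-dihydro-4H-chromen-4-one, via cesium alkoxide 14 (not isolated), via aryne 15 (not isolated)
Conditions: CsF (4 equiv), 18-crown-6 (1 equiv), THF, 0 °C to rt, 13 (1.5 equiv) added slowly
Reagents that add atoms: none
Why: Proposed new method: fluoride attacks both silicon atoms, so that 13 gives aryne 15 by loss of triflate while 5 gives the proton-free cesium alkoxide 14; the alkoxide adds to the aryne at C8a and the C4a aryl anion so formed, with no proton to pick up, attacks the ester carbonyl and expels methoxide (removed as MeOSiMe3), which forms O1–C8a and C4–C4a in one operation. The closest known reaction types are the aryne annulation of ortho-hydroxy benzoates to xanthones and the aryne ring expansion of N–H β-lactams, both heteroatom addition followed by intramolecular acyl capture; new here is the aliphatic secondary β-oxy ester as the partner. Ring C is closed by 6-exo-trig attack of the C4a anion on the ester carbonyl after the intermolecular C–O bond formation. No stereocentre is created: C2 was set in step 3 and none of its four bonds is touched, so the (S) configuration is carried through unchanged. The step needs regioselective addition (oxygen to C8a, carbanion at C4a), secured by the C5 methoxy group, whose inductive pull distorts the aryne and stabilises charge at the adjacent C4a as in 3-methoxybenzyne, against the steric shielding of C8a by the C8 prenyl group. It also needs acyl capture to beat protonation, secured by the silyl ether (no O–H in the flask) and by THF, which offers no acidic C–H.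

Step 9
Reactants: 16 (2S)-5,7-dimethoxy-2-[4-methoxy-3-(methoxymethoxy)phenyl]-8-(3-methylbut-2-en-1-yl)-2,3-dihydro-4H-chromen-4-one
Product: 17 (2S)-2-(3-hydroxy-4-methoxyphenyl)-5,7-dimethoxy-8-(3-methylbut-2-en-1-yl)-2,3-dihydro-4H-chromen-4-one
Conditions: HCl (1 M in MeOH), 40 °C
Reagents that add atoms: none
Why: Acid-catalysed acetal exchange with methanol releases the C3' phenol and dimethoxymethane; the prenyl alkene has no free ortho phenol to cyclise onto and C2 has no low-energy epimerisation path under dilute acid.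

Step 10
Reactants: 17 (2S)-2-(3-hydroxy-4-methoxyphenyl)-5,7-dimethoxy-8-(3-methylbut-2-en-1-yl)-2,3-dihydro-4H-chromen-4-one
Product: 18 (2S)-5-hydroxy-2-(3-hydroxy-4-methoxyphenyl)-7-methoxy-8-(3-methylbut-2-en-1-yl)-2,3-dihydro-4H-chromen-4-one (CNP0228678.1)
Conditions: MgI2·OEt2 (3 equiv), THF, 60 °C; aq. HCl (0.5 M) work-up
Reagents that add atoms: none
Why: Chelation-controlled ether cleavage: Mg bound between the C4 carbonyl oxygen and the peri C5 methoxy oxygen activates that methyl group alone for SN2 attack by iodide, a known selectivity for peri-methoxy aryl ketones that should spare the C7 and C4' methyl ethers and the prenyl group.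

Compound list
1 | 1-(3-hydroxy-4-methoxyphenyl)ethanone | CC(=O)c1ccc(OC)c(O)c1 | starting material
2 | 1-[4-methoxy-3-(methoxymethoxy)phenyl]ethanone | CC(=O)c1ccc(OC)c(OCOC)c1 | intermediate
3 | methyl 3-[4-methoxy-3-(methoxymethoxy)phenyl]-3-oxopropanoate | COC(=O)CC(=O)c1ccc(OC)c(OCOC)c1 | intermediate
4 | methyl (3S)-3-hydroxy-3-[4-methoxy-3-(methoxymethoxy)phenyl]propanoate | COC(=O)C[C@H](O)c1ccc(OC)c(OCOC)c1 | intermediate
5 | methyl (3S)-3-[4-methoxy-3-(methoxymethoxy)phenyl]-3-[(trimethylsilyl)oxy]propanoate | COC(=O)C[C@H](O[Si](C)(C)C)c1ccc(OC)c(OCOC)c1 | intermediate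
6 | 3,5-dimethoxyphenol | COc1cc(O)cc(OC)c1 | starting material
7 | 3,5-dimethoxyphenyl N-isopropylcarbamate | COc1cc(OC)cc(OC(=O)NC(C)C)c1 | intermediate
8 | 3,5-dimethoxyphenyl N-(tert-butyldimethylsilyl)-N-isopropylcarbamate (formed in situ) | COc1cc(OC)cc(OC(=O)N(C(C)C)[Si](C)(C)C(C)(C)C)c1 | intermediate
9 | 3,5-dimethoxy-2-(trimethylsilyl)phenyl N-(tert-butyldimethylsilyl)-N-isopropylcarbamate (formed in situ) | COc1cc(OC)c([Si](C)(C)C)c(OC(=O)N(C(C)C)[Si](C)(C)C(C)(C)C)c1 | intermediate
10 | 3,5-dimethoxy-2-(3-methylbut-2-en-1-yl)-6-(trimethylsilyl)phenyl N-(tert-butyldimethylsilyl)-N-isopropylcarbamate (formed in situ) | COc1cc(OC)c([Si](C)(C)C)c(OC(=O)N(C(C)C)[Si](C)(C)C(C)(C)C)c1CC=C(C)C | intermediate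
11 | 3,5-dimethoxy-2-(3-methylbut-2-en-1-yl)-6-(trimethylsilyl)phenyl N-isopropylcarbamate | COc1cc(OC)c([Si](C)(C)C)c(OC(=O)NC(C)C)c1CC=C(C)C | intermediate
12 | 3,5-dimethoxy-2-(3-methylbut-2-en-1-yl)-6-(trimethylsilyl)phenol (formed in situ as its phenoxide) | COc1cc(OC)c([Si](C)(C)C)c(O)c1CC=C(C)C | intermediate
13 | 3,5-dimethoxy-2-(3-methylbut-2-en-1-yl)-6-(trimethylsilyl)phenyl trifluoromethanesulfonate | COc1cc(OC)c([Si](C)(C)C)c(OS(=O)(=O)C(F)(F)F)c1CC=C(C)C | intermediate
14 | cesium (1S)-3-methoxy-1-[4-methoxy-3-(methoxymethoxy)phenyl]-3-oxopropan-1-olate (formed in situ) | COC(=O)C[C@H]([O-])c1ccc(OC)c(OCOC)c1.[Cs+] | intermediate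
15 | 3,5-dimethoxy-6-(3-methylbut-2-en-1-yl)benzyne (1,2-didehydrobenzene, formed in situ) | COC1=CC(OC)=C(CC=C(C)C)C#C1 | intermediate
16 | (2S)-5,7-dimethoxy-2-[4-methoxy-3-(methoxymethoxy)phenyl]-8-(3-methylbut-2-en-1-yl)-2,3-dihydro-4H-chromen-4-one | COc1ccc([C@@H]2CC(=O)c3c(OC)cc(OC)c(CC=C(C)C)c3O2)cc1OCOC | intermediate
17 | (2S)-2-(3-hydroxy-4-methoxyphenyl)-5,7-dimethoxy-8-(3-methylbut-2-en-1-yl)-2,3-dihydro-4H-chromen-4-one | COc1ccc([C@@H]2CC(=O)c3c(OC)cc(OC)c(CC=C(C)C)c3O2)cc1O | intermediate
18 | (2S)-5-hydroxy-2-(3-hydroxy-4-methoxyphenyl)-7-methoxy-8-(3-methylbut-2-en-1-yl)-2,3-dihydro-4H-chromen-4-one | COc1ccc([C@@H]2CC(=O)c3c(O)cc(OC)c(CC=C(C)C)c3O2)cc1O | target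

Total steps: 10. Longest linear sequence: 7 steps (steps 1–4, then 8–10).

Steps most likely to fail

Step 8 (Proposed new method). What may go wrong: protonation of the C4a aryl anion before it reaches the ester, which stops the reaction at the open aryl ether; retro-aldol cleavage of the cesium alkoxide; base-induced β-elimination opening ring C of the product, which would erode the configuration at C2; and slow addition next to the C8 prenyl group, which leaves the aryne to oligomerise. The fallback uses known chemistry, sets out from 4 and 13 and comes back at 16. The free alcohol 4 is O-arylated by the aryne under protic conditions (CsF, MeCN, rt; same regiochemistry, the C4a anion takes the O–H proton) to give methyl (3S)-3-[3,5-dimethoxy-2-(3-methylbut-2-en-1-yl)phenoxy]-3-[4-methoxy-3-(methoxymethoxy)phenyl]propanoate F1. Saponification (LiOH, THF/H2O, 0 °C) should give (3S)-3-[3,5-dimethoxy-2-(3-methylbut-2-en-1-yl)phenoxy]-3-[4-methoxy-3-(methoxymethoxy)phenyl]propanoic acid F2. Intramolecular Friedel–Crafts acylation through the mixed anhydride (TFAA, CH2Cl2, 0 °C) then closes ring C at C4a, the only position the tether can reach, and returns 16.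

Step 6. What may go wrong: consumption of the second charge of n-BuLi by leftover TMSCl, which leaves 9 unprenylated; metalation at C4 between the two methoxy groups; carbamoyl migration (anionic ortho-Fries) on warming; or γ-attack on the allylic bromide leading to the 1,1-dimethylallyl isomer. The fallback sets out from 6 and comes back at 11. The prenyl group is introduced first by ortho-selective C-alkylation of the sodium phenoxide (NaH, prenyl bromide, toluene, rt) to give 3,5-dimethoxy-2-(3-methylbut-2-en-1-yl)phenol F3. Addition to i-PrNCO (cat. Et3N) gives 3,5-dimethoxy-2-(3-methylbut-2-en-1-yl)phenyl N-isopropylcarbamate F4. A single silylation–metalation sequence (TBSOTf, TMEDA; n-BuLi, TMEDA, −78 °C; TMSCl; aq. NH4Cl) then runs through 3,5-dimethoxy-2-(3-methylbut-2-en-1-yl)phenyl N-(tert-butyldimethylsilyl)-N-isopropylcarbamate F5 and 10 to 11. Ring metalation between carbamate and methoxy is expected to outrun lateral deprotonation at −78 °C.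

Step 10. What may go wrong: Lewis-acid-assisted opening of ring C to the 2'-hydroxychalcone and reclosure, which would erode the configuration at C2; addition of HI across the prenyl double bond; and loss of the C4' methyl group through chelation to the neighbouring free C3' phenol. The fallback sets out from 5 and comes back at 18; it carries the C5 oxygen as a MOM ether so that no Lewis-acid ether cleavage is needed. 5-Methoxybenzene-1,3-diol F6 (purchased) is mono-protected (MOMCl 1 equiv, i-Pr2NEt; statistical, diol recycled) to 3-methoxy-5-(methoxymethoxy)phenol F7. Carbamoylation (ClCONEt2, K2CO3, MeCN) gives 3-methoxy-5-(methoxymethoxy)phenyl N,N-diethylcarbamate F8. Metalation between the two strongest directing groups (sec-BuLi, TMEDA, THF, −78 °C; TMSCl) gives 5-methoxy-3-(methoxymethoxy)-2-(trimethylsilyl)phenyl N,N-diethylcarbamate F9. Prenylation at the remaining position beside the carbamate (sec-BuLi, TMEDA; CuBr·SMe2; prenyl bromide) gives 3-methoxy-5-(methoxymethoxy)-2-(3-methylbut-2-en-1-yl)-6-(trimethylsilyl)phenyl N,N-diethylcarbamate F10. Reductive carbamate cleavage (LiAlH4, THF) gives 3-methoxy-5-(methoxymethoxy)-2-(3-methylbut-2-en-1-yl)-6-(trimethylsilyl)phenol F11, and triflation (Tf2O, pyridine) gives 3-methoxy-5-(methoxymethoxy)-2-(3-methylbut-2-en-1-yl)-6-(trimethylsilyl)phenyl trifluoromethanesulfonate F12. Under the conditions of step 8, F12 and 5 should give, through 5-methoxy-3-(methoxymethoxy)-6-(3-methylbut-2-en-1-yl)benzyne F13, (2S)-7-methoxy-5-(methoxymethoxy)-2-[4-methoxy-3-(methoxymethoxy)phenyl]-8-(3-methylbut-2-en-1-yl)-2,3-dihydro-4H-chromen-4-one F14. HCl in MeOH then removes both acetals and gives 18.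

Further compounds
F1 | step 8 | methyl (3S)-3-[3,5-dimethoxy-2-(3-methylbut-2-en-1-yl)phenoxy]-3-[4-methoxy-3-(methoxymethoxy)phenyl]propanoate | COC(=O)C[C@H](Oc1cc(OC)cc(OC)c1CC=C(C)C)c1ccc(OC)c(OCOC)c1
F2 | step 8 | (3S)-3-[3,5-dimethoxy-2-(3-methylbut-2-en-1-yl)phenoxy]-3-[4-methoxy-3-(methoxymethoxy)phenyl]propanoic acid | OC(=O)C[C@H](Oc1cc(OC)cc(OC)c1CC=C(C)C)c1ccc(OC)c(OCOC)c1
F3 | step 6 | 3,5-dimethoxy-2-(3-methylbut-2-en-1-yl)phenol | COc1cc(O)c(CC=C(C)C)c(OC)c1
F4 | step 6 | 3,5-dimethoxy-2-(3-methylbut-2-en-1-yl)phenyl N-isopropylcarbamate | COc1cc(OC(=O)NC(C)C)c(CC=C(C)C)c(OC)c1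
F5 | step 6 | 3,5-dimethoxy-2-(3-methylbut-2-en-1-yl)phenyl N-(tert-butyldimethylsilyl)-N-isopropylcarbamate | COc1cc(OC(=O)N(C(C)C)[Si](C)(C)C(C)(C)C)c(CC=C(C)C)c(OC)c1
F6 | step 10 | 5-methoxybenzene-1,3-diol (purchased) | COc1cc(O)cc(O)c1
F7 | step 10 | 3-methoxy-5-(methoxymethoxy)phenol | COCOc1cc(O)cc(OC)c1
F8 | step 10 | 3-methoxy-5-(methoxymethoxy)phenyl N,N-diethylcarbamate | CCN(CC)C(=O)Oc1cc(OC)cc(OCOC)c1
F9 | step 10 | 5-methoxy-3-(methoxymethoxy)-2-(trimethylsilyl)phenyl N,N-diethylcarbamate | CCN(CC)C(=O)Oc1cc(OC)cc(OCOC)c1[Si](C)(C)C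
F10 | step 10 | 3-methoxy-5-(methoxymethoxy)-2-(3-methylbut-2-en-1-yl)-6-(trimethylsilyl)phenyl N,N-diethylcarbamate | CCN(CC)C(=O)Oc1c(CC=C(C)C)c(OC)cc(OCOC)c1[Si](C)(C)C
F11 | step 10 | 3-methoxy-5-(methoxymethoxy)-2-(3-methylbut-2-en-1-yl)-6-(trimethylsilyl)phenol | COCOc1cc(OC)c(CC=C(C)C)c(O)c1[Si](C)(C)C
F12 | step 10 | 3-methoxy-5-(methoxymethoxy)-2-(3-methylbut-2-en-1-yl)-6-(trimethylsilyl)phenyl trifluoromethanesulfonate | COCOc1cc(OC)c(CC=C(C)C)c(OS(=O)(=O)C(F)(F)F)c1[Si](C)(C)C
F13 | step 10 | 5-methoxy-3-(methoxymethoxy)-6-(3-methylbut-2-en-1-yl)benzyne (formed in situ) | COCOC1=CC(OC)=C(CC=C(C)C)C#C1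
F14 | step 10 | (2S)-7-methoxy-5-(methoxymethoxy)-2-[4-methoxy-3-(methoxymethoxy)phenyl]-8-(3-methylbut-2-en-1-yl)-2,3-dihydro-4H-chromen-4-one | COc1ccc([C@@H]2CC(=O)c3c(OCOC)cc(OC)c(CC=C(C)C)c3O2)cc1OCOC
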